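**Assumptions**

- α-Humulene (sold at ≥96 % purity by catalogue suppliers) is taken as a commercially available starting material; it supplies the 11-membered ring and both E-trisubstituted alkenes.
- (R)-DTBM-SEGPHOS is written as the ligand enantiomer that gives the (S)-boronate; this is a working assignment, to be checked on the first run by Mosher ester analysis of the derived alcohol. If the sense is reversed, the (S)-ligand is used and nothing else changes.

**Retrosynthetic overview**

1. The (Z)-cinnamate C=C is cut by an Ando-type Z-selective Horner–Wadsworth–Emmons reaction between the (diphenoxyphosphoryl)acetate of the ring alcohol and O-TBS-4-hydroxybenzaldehyde; the phenol is unmasked last.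
2. The phosphonoacetate comes from the secondary alcohol by bromoacetylation, then P–C bond formation (Michaelis–Becker).
3. The carbinol C–O bond and the only stereocentre come from a C–B bond made by a site-, regio- and enantioselective CuH-catalysed hydroboration of the single 1,2-disubstituted alkene of α-humulene (new step).
4. Rings: the 11-membered carbocycle is bought intact as α-humulene, so no ring is formed in the route.

**Route**

Step 1
Reactants: 1 α-humulene [(1E,4E,8E)-2,6,6,9-tetramethylcycloundeca-1,4,8-triene]; 2 pinacolborane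
Product: 3 2-[(1S,3E,7E)-3,7,10,10-tetramethylcycloundeca-3,7-dien-1-yl]-4,4,5,5-tetramethyl-1,3,2-dioxaborolane
Conditions: CuCl (5 mol %), KOtBu (10 mol %), (R)-DTBM-SEGPHOS (5.5 mol %), HBpin (2.0 equiv), cyclohexane, 40 °C, 48 h
Reagents that add atoms: pinacolborane, CC1(C)OBOC1(C)C
Why: Proposed new method: the bulky bisphosphine-ligated monovalent copper hydride should insert only the strained trans-1,2-disubstituted alkene (unactivated trisubstituted alkenes do not undergo hydrocupration), place copper on the carbon remote from the quaternary CMe2 carbon for steric reasons and hydride on the neopentyl carbon, and select one alkene face from the rapidly interconverting planar-chiral ring conformers (Curtin–Hammett control, setting C1 as S); the secondary alkylcopper is then borylated by HBpin with retention (sigma-bond metathesis). The closest known reaction type is the CuH/DTBM-SEGPHOS enantioselective hydroboration of acyclic internal alkenes bearing a polar directing group, together with CuH hydroamination of simple trans-alkenes; neither has been shown on a non-directed macrocyclic polyene with site selection among three alkenes.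

Step 2
Reactants: 3 the (S)-pinacol boronate; 4 hydrogen peroxide
Product: 5 (1S,3E,7E)-3,7,10,10-tetramethylcycloundeca-3,7-dien-1-ol
Conditions: 30 % aq. H2O2, 3 M NaOH, THF, 0 °C → rt
Reagents that add atoms: hydrogen peroxide, OO
Why: Alkaline peroxide oxidation of an alkylboronate proceeds by 1,2-migration of carbon from boron to oxygen with retention, so the S configuration is carried over; unactivated alkenes are inert to HOO−.

Step 3
Reactants: 5 the (S)-alcohol; 6 bromoacetic acid
Product: 7 (1S,3E,7E)-3,7,10,10-tetramethylcycloundeca-3,7-dien-1-yl 2-bromoacetate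
Conditions: BrCH2CO2H (1.3 equiv), DCC (1.3 equiv), DMAP (5 mol %), CH2Cl2, 0 °C
Reagents that add atoms: bromoacetic acid, OC(=O)CBr
Why: Steglich esterification acylates the secondary alcohol under near-neutral conditions without touching the C–O bond of the stereocentre or the acid-sensitive ring alkenes.

Step 4
Reactants: 7 the bromoacetate; 8 diphenyl phosphite
Product: 9 (1S,3E,7E)-3,7,10,10-tetramethylcycloundeca-3,7-dien-1-yl 2-(diphenoxyphosphoryl)acetate
Conditions: (PhO)2P(O)H (1.2 equiv), Et3N (1.5 equiv), CH2Cl2, 0 °C → rt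
Reagents that add atoms: diphenyl phosphite, O=[PH](Oc1ccccc1)Oc1ccccc1
Why: Michaelis–Becker alkylation: the amine-generated phosphite anion displaces the activated primary α-bromide (SN2), the way Ando-type phosphonoacetates are made from bromoacetates.

Step 5
Reactants: 9 the diphenyl phosphonoacetate; 10 4-[(tert-butyldimethylsilyl)oxy]benzaldehyde
Product: 12 (1S,3E,7E)-3,7,10,10-tetramethylcycloundeca-3,7-dien-1-yl (2Z)-3-{4-[(tert-butyldimethylsilyl)oxy]phenyl}prop-2-enoate, via sodium phosphonoacetate enolate 11 (not isolated)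
Conditions: NaH (1.1 equiv), THF, 0 °C, 20 min; then 10 (1.2 equiv), −78 → 0 °C
Reagents that add atoms: 4-[(tert-butyldimethylsilyl)oxy]benzaldehyde, O=Cc1ccc(O[Si](C)(C)C(C)(C)C)cc1
Why: Ando-type Z-selective Horner–Wadsworth–Emmons olefination: the electron-poor diaryl phosphonate makes elimination from the kinetically formed cis-oxaphosphetane fast, giving the Z-enoate (typically about 9:1 or better with aryl aldehydes, minor E isomer removed on silica); C1 is not involved.

Step 6
Reactants: 12 the O-TBS (Z)-cinnamate
Product: 13 (1S,3E,7E)-3,7,10,10-tetramethylcycloundeca-3,7-dien-1-yl (2Z)-3-(4-hydroxyphenyl)prop-2-enoate (target)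
Conditions: TBAF (1.1 equiv), AcOH (1.2 equiv), THF, 0 °C, 15 min, in the dark
Reagents that add atoms: none
Why: Fluoride-driven cleavage of an aryl silyl ether is fast at 0 °C; acetic acid buffering and exclusion of light prevent phenoxide-mediated or photochemical Z-to-E isomerisation and leave the ester and ring alkenes intact.

**Compound list**

1 | α-humulene, (1E,4E,8E)-2,6,6,9-tetramethylcycloundeca-1,4,8-triene | C/C1=C\CC(C)(C)/C=C/C/C(C)=C/CC1 | starting material
2 | pinacolborane (4,4,5,5-tetramethyl-1,3,2-dioxaborolane) | CC1(C)OBOC1(C)C | starting material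
3 | 2-[(1S,3E,7E)-3,7,10,10-tetramethylcycloundeca-3,7-dien-1-yl]-4,4,5,5-tetramethyl-1,3,2-dioxaborolane | C/C1=C\CC(C)(C)C[C@H](B2OC(C)(C)C(C)(C)O2)C/C(C)=C/CC1 | intermediate
4 | hydrogen peroxide | OO | starting material
5 | (1S,3E,7E)-3,7,10,10-tetramethylcycloundeca-3,7-dien-1-ol | C/C1=C\CC(C)(C)C[C@H](O)C/C(C)=C/CC1 | intermediate
6 | bromoacetic acid | OC(=O)CBr | starting material
7 | (1S,3E,7E)-3,7,10,10-tetramethylcycloundeca-3,7-dien-1-yl 2-bromoacetate | C/C1=C\CC(C)(C)C[C@H](OC(=O)CBr)C/C(C)=C/CC1 | intermediate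
8 | diphenyl phosphite | O=[PH](Oc1ccccc1)Oc1ccccc1 | starting material
9 | (1S,3E,7E)-3,7,10,10-tetramethylcycloundeca-3,7-dien-1-yl 2-(diphenoxyphosphoryl)acetate | C/C1=C\CC(C)(C)C[C@H](OC(=O)CP(=O)(Oc2ccccc2)Oc2ccccc2)C/C(C)=C/CC1 | intermediate
10 | 4-[(tert-butyldimethylsilyl)oxy]benzaldehyde | O=Cc1ccc(O[Si](C)(C)C(C)(C)C)cc1 | starting material
11 | sodium enolate of 9 (sodium phosphonoacetate enolate) | C/C1=C\CC(C)(C)C[C@H](OC(=O)[CH-]P(=O)(Oc2ccccc2)Oc2ccccc2)C/C(C)=C/CC1.[Na+] | intermediate
12 | (1S,3E,7E)-3,7,10,10-tetramethylcycloundeca-3,7-dien-1-yl (2Z)-3-{4-[(tert-butyldimethylsilyl)oxy]phenyl}prop-2-enoate | C/C1=C\CC(C)(C)C[C@H](OC(=O)/C=C\c2ccc(O[Si](C)(C)C(C)(C)C)cc2)C/C(C)=C/CC1 | intermediate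
13 | (1S,3E,7E)-3,7,10,10-tetramethylcycloundeca-3,7-dien-1-yl (2Z)-3-(4-hydroxyphenyl)prop-2-enoate | C/C1=C\CC(C)(C)C[C@H](OC(=O)/C=C\c2ccc(O)cc2)C/C(C)=C/CC1 | target

**Summary**

Total step count: 6. Longest linear sequence: 6 steps (1 → 13).

Three steps most likely to fail:

Step 1 (the proposed new method). The hindered trans-alkene next to the quaternary carbon may insert into CuH slowly, and the ee from conformer selection is untested. The fallback uses known chemistry, sets out from 1 and comes back at 5. Compound 1 is hydroborated with catecholborane under RhCl(PPh3)3 catalysis (THF, rt), a known reaction that leaves trisubstituted alkenes untouched and puts boron on the less hindered carbon. This gives racemic 2-[(3E,7E)-3,7,10,10-tetramethylcycloundeca-3,7-dien-1-yl]-1,3,2-benzodioxaborole F1, which is not isolated but oxidised in the same flask (H2O2, NaOH) to rac-(3E,7E)-3,7,10,10-tetramethylcycloundeca-3,7-dien-1-ol F2. Acylation with (1S)-(−)-camphanic chloride (pyridine, DMAP cat., CH2Cl2) gives two diastereomers: (1S,3E,7E)-3,7,10,10-tetramethylcycloundeca-3,7-dien-1-yl (1S,4R)-camphanate F3 and (1R,3E,7E)-3,7,10,10-tetramethylcycloundeca-3,7-dien-1-yl (1S,4R)-camphanate F4. These are separated by crystallisation or preparative HPLC and assigned by X-ray, and F3 is saponified (LiOH, THF/H2O) to 5. The same camphanate crystallisation can upgrade material from step 1 if its ee is insufficient.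

Step 5. The electron-rich aldehyde reacts slowly and the Z:E ratio may erode on warming. The fallback sets out from 5 and comes back at 12, building the Z-alkene by alkyne semi-reduction instead of olefination. Commercial tert-butyl(4-ethynylphenoxy)dimethylsilane is deprotonated (n-BuLi, THF, −78 °C) to lithium {4-[(tert-butyldimethylsilyl)oxy]phenyl}acetylide F5 (not isolated), which is carboxylated with CO2 to 3-{4-[(tert-butyldimethylsilyl)oxy]phenyl}prop-2-ynoic acid F6. Steglich esterification of 5 with F6 (DCC, DMAP cat., CH2Cl2, 0 °C) gives (1S,3E,7E)-3,7,10,10-tetramethylcycloundeca-3,7-dien-1-yl 3-{4-[(tert-butyldimethylsilyl)oxy]phenyl}prop-2-ynoate F7. Cis-semihydrogenation (H2 1 atm, Pd/CaCO3 poisoned with Pb(OAc)2, quinoline, EtOAc, rt) then gives 12; the trisubstituted ring alkenes are not reduced by the poisoned catalyst.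

Step 4. Et3N may be quaternised by the bromoacetate, or phenoxide may be lost from phosphorus, lowering the yield on the valuable substrate. The fallback sets out from 5 and comes back at 9, bypassing 7: the P–C bond is made on a simple ester and the finished acid is transferred to the alcohol. tert-Butyl bromoacetate, diphenyl phosphite and Et3N (CH2Cl2, 0 °C) give tert-butyl 2-(diphenoxyphosphoryl)acetate F8. TFA/CH2Cl2 cleaves this to 2-(diphenoxyphosphoryl)acetic acid F9, which is coupled with 5 (DCC, DMAP cat., CH2Cl2, 0 °C) to give 9.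

**Further compounds**

F1 | step 1 | 2-[(3E,7E)-3,7,10,10-tetramethylcycloundeca-3,7-dien-1-yl]-1,3,2-benzodioxaborole (racemic) | C/C1=C\CC(C)(C)CC(B2Oc3ccccc3O2)C/C(C)=C/CC1
F2 | step 1 | rac-(3E,7E)-3,7,10,10-tetramethylcycloundeca-3,7-dien-1-ol | C/C1=C\CC(C)(C)CC(O)C/C(C)=C/CC1
F3 | step 1 | (1S,3E,7E)-3,7,10,10-tetramethylcycloundeca-3,7-dien-1-yl (1S,4R)-camphanate | C/C1=C\CC(C)(C)C[C@H](OC(=O)[C@@]23CC[C@@](C)(C(=O)O2)C3(C)C)C/C(C)=C/CC1
F4 | step 1 | (1R,3E,7E)-3,7,10,10-tetramethylcycloundeca-3,7-dien-1-yl (1S,4R)-camphanate | C/C1=C\CC(C)(C)C[C@@H](OC(=O)[C@@]23CC[C@@](C)(C(=O)O2)C3(C)C)C/C(C)=C/CC1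
F5 | step 5 | lithium {4-[(tert-butyldimethylsilyl)oxy]phenyl}acetylide | [Li+].[C-]#Cc1ccc(O[Si](C)(C)C(C)(C)C)cc1
F6 | step 5 | 3-{4-[(tert-butyldimethylsilyl)oxy]phenyl}prop-2-ynoic acid | OC(=O)C#Cc1ccc(O[Si](C)(C)C(C)(C)C)cc1
F7 | step 5 | (1S,3E,7E)-3,7,10,10-tetramethylcycloundeca-3,7-dien-1-yl 3-{4-[(tert-butyldimethylsilyl)oxy]phenyl}prop-2-ynoate | C/C1=C\CC(C)(C)C[C@H](OC(=O)C#Cc2ccc(O[Si](C)(C)C(C)(C)C)cc2)C/C(C)=C/CC1
F8 | step 4 | tert-butyl 2-(diphenoxyphosphoryl)acetate | CC(C)(C)OC(=O)CP(=O)(Oc1ccccc1)Oc1ccccc1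
F9 | step 4 | 2-(diphenoxyphosphoryl)acetic acid | OC(=O)CP(=O)(Oc1ccccc1)Oc1ccccc1
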